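**Retrosynthetic overview**
1. The strategy rests on ring B: C9 carries the two-carbon unit C11–C12 directly beside the C8=C17 exocyclic methylene, and C6 is oxygenated. Cutting C8–C9 gives a C8 vinyl radical (from a 2-bromoallyl arm on C5–C6) and a C9=C11 enoate on C10 of ring A.
2. Side chain and acetate come last: C12 ester → aldehyde → Z-vinyl iodide → vinyl coupling (12Z,14-diene); OTBS → OAc.
3. Precursor: C6 from the C5 aldehyde and 2-bromoallylindium, its configuration fixed by oxidation and CBS reduction. The enoate on C10 comes from hydrogen-atom-transfer coupling of the ring alkene C1=C10 with methyl acrylate, then selenoxide desaturation.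
4. Ring A is formed first, by a BINOL-templated Diels–Alder of a dienol with methyl acrylate (bonds C4–C5 and C2–C3) that gives a cis-lactone, methylated at C4. Ring B is formed second, in the key step.

Key step: step 13

Remark: ring atoms carry their labdane numbers (C1–C20) throughout; α/β refer to the target drawn with the C10 methyl β.
Assumption: (S)-BINOL is taken to give the (3aS,7aS) lactone in step 2; if the template has the opposite sense, (R)-BINOL is used and nothing else changes.

**Route**

Step 1
Reactants: 1 (2E)-3-methylpent-2-en-4-yn-1-ol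
Product: 2 (2E)-3-methylpenta-2,4-dien-1-ol
Conditions: H2 (1 atm), Pd/CaCO3 poisoned with Pb(OAc)2, quinoline, EtOAc, 0 °C, stopped after 1 equiv H2
Reagents that add atoms: none
Why: Semihydrogenation on the lead- and quinoline-poisoned palladium surface reduces the terminal alkyne to the vinyl group and stops there, leaving the E trisubstituted alkene, so the diene carries its C5 substituent pointing outward.

Step 2
Reactants: 2 (2E)-3-methylpenta-2,4-dien-1-ol; 3 methyl acrylate
Product: 5 (3aS,7aS)-4-methyl-3a,6,7,7a-tetrahydro-2-benzofuran-1(3H)-one (cis-fused lactone: C19 carbonyl on C4; O–C6 on C5), via hydroxy ester adduct 4 (not isolated)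
Conditions: (S)-BINOL (10 mol%), Me2Zn (1.0 equiv), MeMgBr (1.0 equiv), CH2Cl2, 0 °C → rt; then 1 M HCl
Reagents that add atoms: none
Why: Diels–Alder reaction by Lewis-acid-templated self-assembly: dienolate and acrylate are held on the Zn/Mg BINOLate, so the cycloaddition is in effect intramolecular, which enforces the C4–C5 regiochemistry against the para-directing C10 methyl and the endo mode (C6 and C19 cis, so alkoxide 4 closes to the lactone), while the BINOL ligand selects the face that sets C5 (C4 is re-made in step 3); ring A is formed here.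

Step 3
Reactants: 5 cis-lactone
Product: 6 (3aR,7aS)-4,7a-dimethyl-3a,6,7,7a-tetrahydro-2-benzofuran-1(3H)-one
Conditions: LDA, THF, −78 °C; MeI, −78 → −20 °C
Reagents that add atoms: iodomethane CI
Why: Lactone enolate alkylation: C4–H is the only acidic hydrogen and MeI enters syn to H-5 because the ring fusion stays cis, giving quaternary C4 with CH3 α and the C19 carbonyl β, cis to C6.

Step 4
Reactants: 6 methylated cis-lactone
Product: 9 (1S,2R)-1,3-dimethyl-2-[(triethylsilyloxy)methyl]cyclohex-3-ene-1-carboxylic acid, via potassium hydroxy carboxylate 7 (not isolated), via bis(triethylsilyl) derivative 8 (not isolated)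
Conditions: KOH, MeOH/H2O, 65 °C; evaporate; TESCl, imidazole, DMF, 0 °C → rt; pH 7 phosphate buffer work-up; used at once
Reagents that add atoms: potassium hydroxide [K+].[OH-]; chlorotriethylsilane CC[Si](Cl)(CC)CC
Why: Saponification followed by silylation: hydroxide opens the α-quaternary γ-lactone and both oxygens are silylated before the hydroxy acid can close again, the silyl ester then hydrolysing on neutral aqueous work-up while the hindered primary TES ether stays.

Step 5
Reactants: 9 TES-ether acid
Product: 10 methyl (1S,2R)-1,3-dimethyl-2-[(triethylsilyloxy)methyl]cyclohex-3-ene-1-carboxylate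
Conditions: MeI, K2CO3, DMF, rt
Reagents that add atoms: iodomethane CI
Why: Carboxylate O-alkylation (SN2 at MeI) esterifies the hindered C19 acid at oxygen, where the quaternary C4 does not slow the reaction, and leaves the TES ether alone.

Step 6
Reactants: 10 ring A alkene ester; 3 methyl acrylate
Product: 11 saturated diester (ring A: 4α-CH3, 4β-CO2Me, 5α-H, 5β-CH2OTES, 10β-CH3, 10α-CH2CH2CO2Me)
Conditions: Fe(acac)3 (30 mol%), PhSiH3, EtOH/(CH2OH)2, 60 °C
Reagents that add atoms: none
Why: Iron-hydride hydrogen-atom-transfer reductive olefin coupling (a Giese addition): H• goes to C1, the tertiary C10 radical adds to methyl acrylate and the α-ester radical is reduced and protonated; addition on the α face is expected because in the half-chair with the C19 ester axial only H-5 flanks that face, whereas the β face is screened by the axial ester or, in the other half-chair, by the axial C6 arm, which puts the chain α and the methyl β.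

Step 7
Reactants: 11 saturated diester
Product: 14 E-enoate (ring A as in 11 with 10α-CH=CH–CO2Me), via α-phenylselanyl ester 12 (not isolated), via selenoxide 13 (not isolated)
Conditions: LDA, THF, −78 °C; PhSeBr; then 30% H2O2, pyridine, CH2Cl2, 0 °C → rt
Reagents that add atoms: none
Why: α-Selenenylation and selenoxide syn-elimination: only C11 has enolisable hydrogens (C19 sits on quaternary C4) and only C9 offers a β-hydrogen, so the E C9=C11 enoate results.

Step 8
Reactants: 14 E-enoate TES ether
Product: 15 aldehyde (5β-CHO; C6 is the formyl carbon)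
Conditions: (COCl)2, DMSO, CH2Cl2, −78 → −40 °C; Et3N, −78 → 0 °C
Reagents that add atoms: none
Why: Swern oxidation of a primary triethylsilyl ether: the chlorosulfonium reagent cleaves and oxidises the primary TES ether in one operation, so the free γ-hydroxy ester, which would close back to the lactone, never appears, and C5 is slow to enolise between two quaternary carbons.

Step 9
Reactants: 15 aldehyde; 16 2,3-dibromoprop-1-ene
Product: 17 homoallylic alcohol (2-bromoallyl carbinol at C6, both C6 epimers)
Conditions: In powder, THF/H2O (1:1), rt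
Reagents that add atoms: none
Why: Barbier-type indium-mediated allylation: the 2-bromoallylindium formed in the flask adds to the hindered aldehyde and not to the esters or the enoate; the two quaternary neighbours of C5 are nearly alike, so no useful Felkin bias is expected and C6 is set in steps 10 and 11.

Step 10
Reactants: 17 alcohol mixture
Product: 18 2-bromoallyl ketone (C6=O)
Conditions: Dess–Martin periodinane, NaHCO3, CH2Cl2, 0 °C → rt
Reagents that add atoms: none
Why: Dess–Martin oxidation under buffered neutral conditions converges both epimers on the β,γ-unsaturated ketone without moving the alkene into conjugation or epimerising C5.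

Step 11
Reactants: 18 ketone
Product: 19 (6S)-alcohol
Conditions: (R)-2-methyl-CBS-oxazaborolidine [(R)-1-methyl-3,3-diphenyltetrahydro-1H,3H-pyrrolo[1,2-c][1,3,2]oxazaborole] (20 mol%), catecholborane, toluene, −78 → −40 °C; pH 7 buffer
Reagents that add atoms: none
Why: Corey–Bakshi–Shibata reduction: with ring carbon C5 as the large group and the 2-bromoallyl CH2 as the small one, the (R)-catalyst delivers hydride to the face that gives the 6S alcohol (catalyst control), and catecholborane at low temperature spares the enoate and the vinyl bromide.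

Step 12
Reactants: 19 (6S)-alcohol
Product: 20 key-step precursor (6S)-silyl ether (ring A: 4α-CH3, 4β-CO2Me, 5α-H, 10β-CH3, 10α-E-CH=CH–CO2Me; arm CH(OTBS)CH2C(Br)=CH2 on C5)
Conditions: TBSOTf, 2,6-lutidine, CH2Cl2, −78 → 0 °C, on the crude alcohol
Reagents that add atoms: tert-butyldimethylsilyl triflate CC(C)(C)[Si](C)(C)OS(=O)(=O)C(F)(F)F
Why: Silylation with the triflate protects the hindered secondary alcohol quickly, before it can lactonise onto C19.

Step 13
Reactants: 20 key-step precursor
Product: 21 dimethyl 6α-(tert-butyldimethylsilyloxy)-13,14,15,16-tetranorlabd-8(17)-ene-12,19-dioate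
Conditions: Bu3SnH (1.3 equiv), AIBN (cat.), benzene (0.005 M), 80 °C, syringe-pump addition over 6 h
Reagents that add atoms: none
Why: Bu3Sn• abstracts bromine from 20 and the σ-vinyl radical at C8 adds to C9, the β-carbon of the E-enoate, in a 6-exo-trig closure of ring B (bond C8–C9), after which the ester-stabilised C11 radical takes hydrogen from Bu3SnH; this is the known tin hydride cyclisation of a 2-bromoallyl-derived vinyl radical onto an α,β-unsaturated ester. Only the ring A chair with the C5 and C10 arms both equatorial can reach the transition state, so the preset trans relationship of C5 and C10 becomes the trans ring fusion. The one new stereocenter, C9, is set in a chair-like transition state of the forming ring with the C6 silyloxy group equatorial and the acceptor alkene pseudo-equatorial (C11 turned away from C1 and anti to C5–C10), so H-9 ends α and the CH2CO2Me chain β. The step needs 6-exo over 7-endo attack and cyclisation over direct reduction of the vinyl radical. The first is secured by the enoate polarisation (attack at C9 gives the stabilised radical), the second by slow addition of Bu3SnH at high dilution and by the lack of any C–H within 1,5-reach of C8 (C4 and C10 are quaternary).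

Step 14
Reactants: 21 cyclised diester
Product: 22 methyl 6α-(tert-butyldimethylsilyloxy)-12-oxo-13,14,15,16-tetranorlabd-8(17)-en-19-oate
Conditions: DIBAL-H (1.1 equiv), CH2Cl2, −78 °C; aq. potassium sodium tartrate
Reagents that add atoms: none
Why: DIBAL-H half-reduction at −78 °C: the aluminium hemiacetal of the accessible C12 ester survives until work-up, while the axial, neopentyl C19 ester is too hindered to react.

Step 15
Reactants: 22 C12 aldehyde
Product: 23 methyl (12Z)-6α-(tert-butyldimethylsilyloxy)-13-iodo-14,15-dinorlabda-8(17),12-dien-19-oate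
Conditions: EtPPh3I, n-BuLi, THF; I2, −78 °C; NaHMDS, −20 °C; then 22, −78 → −20 °C
Reagents that add atoms: ethyltriphenylphosphonium iodide CC[P+](c1ccccc1)(c1ccccc1)c1ccccc1.[I-]; iodine II
Why: Wittig olefination with the α-iodo ylide Ph3P=C(I)CH3 (Stork–Zhao type): the non-stabilised ylide gives the Z iodoalkene with iodine cis to C11, which fixes the later 12Z geometry.

Step 16
Reactants: 23 Z-vinyl iodide
Product: 24 methyl (12Z)-6α-(tert-butyldimethylsilyloxy)labda-8(17),12,14-trien-19-oate
Conditions: CH2=CHSnBu3, Pd(PPh3)4 (5 mol%), CuI (10 mol%), DMF, 40 °C, dark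
Reagents that add atoms: tributyl(vinyl)stannane C=C[Sn](CCCC)(CCCC)CCCC
Why: Stille coupling proceeds with retention at the vinyl iodide, so the vinyl group takes the place of iodine cis to C11 and the 8(17)-alkene is untouched.

Step 17
Reactants: 24 silyl ether
Product: 25 methyl (12Z)-6α-hydroxylabda-8(17),12,14-trien-19-oate
Conditions: TBAF, THF, rt → 40 °C
Reagents that add atoms: none
Why: Fluoride desilylation; the equatorial 6α-alkoxide cannot reach the axial C19 ester across the trans-decalin, so no lactone forms and the diene is not exposed to acid.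

Step 18
Reactants: 25 6α-alcohol
Product: 26 methyl (12Z)-6α-acetoxylabda-8(17),12,14-trien-19-oate (CNP0212193.2)
Conditions: Ac2O, DMAP (cat.), pyridine, rt
Reagents that add atoms: acetic anhydride CC(=O)OC(C)=O
Why: DMAP-catalysed acylation of the equatorial secondary alcohol gives the acetate without touching any stereocenter.

**Compound list**
1 | (2E)-3-methylpent-2-en-4-yn-1-ol | C#C/C(C)=C/CO | starting material
2 | (2E)-3-methylpenta-2,4-dien-1-ol | C=C/C(C)=C/CO | intermediate
3 | methyl acrylate | C=CC(=O)OC | starting material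
4 | methyl (1S,2S)-2-(hydroxymethyl)-3-methylcyclohex-3-ene-1-carboxylate (cis; metal alkoxide in the flask) | CC1=CCC[C@H](C(=O)OC)[C@@H]1CO | intermediate
5 | (3aS,7aS)-4-methyl-3a,6,7,7a-tetrahydro-2-benzofuran-1(3H)-one | CC1=CCC[C@@H]2C(=O)OC[C@H]12 | intermediate
6 | (3aR,7aS)-4,7a-dimethyl-3a,6,7,7a-tetrahydro-2-benzofuran-1(3H)-one | CC1=CCC[C@]2(C)C(=O)OC[C@H]12 | intermediate
7 | potassium (1S,2R)-2-(hydroxymethyl)-1,3-dimethylcyclohex-3-ene-1-carboxylate | CC1=CCC[C@](C)(C(=O)[O-])[C@@H]1CO.[K+] | intermediate
8 | triethylsilyl (1S,2R)-1,3-dimethyl-2-[(triethylsilyloxy)methyl]cyclohex-3-ene-1-carboxylate | CC1=CCC[C@](C)(C(=O)O[Si](CC)(CC)CC)[C@@H]1CO[Si](CC)(CC)CC | intermediate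
9 | (1S,2R)-1,3-dimethyl-2-[(triethylsilyloxy)methyl]cyclohex-3-ene-1-carboxylic acid | CC1=CCC[C@](C)(C(=O)O)[C@@H]1CO[Si](CC)(CC)CC | intermediate
10 | methyl (1S,2R)-1,3-dimethyl-2-[(triethylsilyloxy)methyl]cyclohex-3-ene-1-carboxylate | CC1=CCC[C@](C)(C(=O)OC)[C@@H]1CO[Si](CC)(CC)CC | intermediate
11 | saturated diester (4α-CH3, 4β-CO2Me, 5α-H, 5β-CH2OTES, 10β-CH3, 10α-CH2CH2CO2Me) | COC(=O)CC[C@@]1(C)CCC[C@](C)(C(=O)OC)[C@@H]1CO[Si](CC)(CC)CC | intermediate
12 | α-phenylselanyl ester (11 with SePh on C11, both C11 epimers) | COC(=O)C([Se]c1ccccc1)C[C@@]2(C)CCC[C@](C)(C(=O)OC)[C@@H]2CO[Si](CC)(CC)CC | intermediate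
13 | selenoxide of 12 | COC(=O)C([Se](=O)c1ccccc1)C[C@@]2(C)CCC[C@](C)(C(=O)OC)[C@@H]2CO[Si](CC)(CC)CC | intermediate
14 | E-enoate TES ether (10α-CH=CH–CO2Me, 5β-CH2OTES) | COC(=O)/C=C/[C@@]1(C)CCC[C@](C)(C(=O)OC)[C@@H]1CO[Si](CC)(CC)CC | intermediate
15 | E-enoate aldehyde (5β-CHO) | COC(=O)/C=C/[C@@]1(C)CCC[C@](C)(C(=O)OC)[C@@H]1C=O | intermediate
16 | 2,3-dibromoprop-1-ene | C=C(Br)CBr | starting material
17 | 2-bromoallyl carbinol, C6 epimer mixture | COC(=O)/C=C/[C@@]1(C)CCC[C@](C)(C(=O)OC)[C@@H]1C(O)CC(Br)=C | intermediate
18 | 2-bromoallyl ketone (C6=O) | COC(=O)/C=C/[C@@]1(C)CCC[C@](C)(C(=O)OC)[C@@H]1C(=O)CC(Br)=C | intermediate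
19 | (6S)-2-bromoallyl carbinol | COC(=O)/C=C/[C@@]1(C)CCC[C@](C)(C(=O)OC)[C@@H]1[C@@H](O)CC(Br)=C | intermediate
20 | key-step precursor, (6S)-TBS ether | COC(=O)/C=C/[C@@]1(C)CCC[C@](C)(C(=O)OC)[C@@H]1[C@@H](O[Si](C)(C)C(C)(C)C)CC(Br)=C | intermediate
21 | dimethyl 6α-(tert-butyldimethylsilyloxy)-13,14,15,16-tetranorlabd-8(17)-ene-12,19-dioate | COC(=O)C[C@H]1C(=C)C[C@H](O[Si](C)(C)C(C)(C)C)[C@@H]2[C@]1(C)CCC[C@]2(C)C(=O)OC | intermediate
22 | methyl 6α-(tert-butyldimethylsilyloxy)-12-oxo-13,14,15,16-tetranorlabd-8(17)-en-19-oate | O=CC[C@H]1C(=C)C[C@H](O[Si](C)(C)C(C)(C)C)[C@@H]2[C@]1(C)CCC[C@]2(C)C(=O)OC | intermediate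
23 | methyl (12Z)-6α-(tert-butyldimethylsilyloxy)-13-iodo-14,15-dinorlabda-8(17),12-dien-19-oate | I/C(C)=C\C[C@H]1C(=C)C[C@H](O[Si](C)(C)C(C)(C)C)[C@@H]2[C@]1(C)CCC[C@]2(C)C(=O)OC | intermediate
24 | methyl (12Z)-6α-(tert-butyldimethylsilyloxy)labda-8(17),12,14-trien-19-oate | C=C/C(C)=C\C[C@H]1C(=C)C[C@H](O[Si](C)(C)C(C)(C)C)[C@@H]2[C@]1(C)CCC[C@]2(C)C(=O)OC | intermediate
25 | methyl (12Z)-6α-hydroxylabda-8(17),12,14-trien-19-oate | C=C/C(C)=C\C[C@H]1C(=C)C[C@H](O)[C@@H]2[C@]1(C)CCC[C@]2(C)C(=O)OC | intermediate
26 | methyl (12Z)-6α-acetoxylabda-8(17),12,14-trien-19-oate, (4S,5R,6S,9S,10R) | C=C/C(C)=C\C[C@H]1C(=C)C[C@H](OC(C)=O)[C@@H]2[C@]1(C)CCC[C@]2(C)C(=O)OC | target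

**Totals and risks**

Total step count: 18. Longest linear sequence: 18 steps (1 → 26; methyl acrylate and 2,3-dibromopropene enter as reagents).

Three steps most likely to fail:

Step 6. What may go wrong: the C10 radical is captured on the wrong (β) face, because the Me/CO2Me and Me/chain pairs on the two flanks are close in size, or the tertiary radical takes hydrogen before it meets the acrylate. Fallback, from 6 back to 11: the radical addition is moved to the cis-fused bicyclic lactone 6, where the lactone ring sits on the β face and the α face is the convex one. The same Fe(acac)3/PhSiH3 coupling with methyl acrylate would give the lactone ester F1. KOH then opens the lactone and hydrolyses the chain ester to the dipotassium hydroxy dicarboxylate F2, TESCl/imidazole gives the tris(triethylsilyl) compound F3, and neutral aqueous work-up gives the diacid TES ether F4. MeI/K2CO3 esterifies both acids and the route is rejoined at 11.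

Step 13. What may go wrong: hydrogen transfer to the vinyl radical before ring closure (debrominated, uncyclised alkene), or bonding to the wrong face of C9. Fallback, from 20 directly to 21: a reductive Heck cyclisation (Pd(OAc)2, PPh3, HCO2Na, Et3N, DMF, 80 °C). Zerovalent palladium inserts into the C8–Br bond, 6-exo syn-carbopalladation of the enoate forms C8–C9, and formate reduces the C11 palladium enolate. No tin hydride is present to intercept the C8 intermediate, and no new compound is needed.

Step 2. What may go wrong: the template fails to override the para-directing C10 methyl of this substituted dienol (regioisomer mixture), or face selection is low. Fallback, from 2 back to 10: auxiliary control in an intermolecular Diels–Alder. Dienol 2 is silylated (TESCl, imidazole) to the triethylsilyl ether F5. Et2AlCl-promoted cycloaddition with (R)-4-benzyl-3-acryloyl-1,3-oxazolidin-2-one at −100 °C (diene endo on the face away from the benzyl group of the aluminium chelate) would give the imide adduct F6, any regioisomer being removed here. MeOMgBr would give the methyl ester F7, and LDA/MeI, with methyl entering anti to the C6 arm, gives 10, which bypasses the lactone.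

**Further compounds**
F1 | step 6 | lactone ester (6 with 10β-CH3 and 10α-CH2CH2CO2Me) | COC(=O)CC[C@@]1(C)CCC[C@]2(C)C(=O)OC[C@H]12
F2 | step 6 | dipotassium hydroxy dicarboxylate | [O-]C(=O)CC[C@@]1(C)CCC[C@](C)(C(=O)[O-])[C@@H]1CO.[K+].[K+]
F3 | step 6 | tris(triethylsilyl) derivative | CC[Si](CC)(CC)OC(=O)CC[C@@]1(C)CCC[C@](C)(C(=O)O[Si](CC)(CC)CC)[C@@H]1CO[Si](CC)(CC)CC
F4 | step 6 | diacid TES ether | OC(=O)CC[C@@]1(C)CCC[C@](C)(C(=O)O)[C@@H]1CO[Si](CC)(CC)CC
F0 | step 13 | none | none
F5 | step 2 | (2E)-3-methylpenta-2,4-dien-1-yl triethylsilyl ether | C=C/C(C)=C/CO[Si](CC)(CC)CC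
F6 | step 2 | (R)-4-benzyl-3-acyl-oxazolidinone Diels–Alder adduct (cis, 4α-H, 5α-H) | CC1=CCC[C@H](C(=O)N2[C@H](Cc3ccccc3)COC2=O)[C@@H]1CO[Si](CC)(CC)CC
F7 | step 2 | methyl (1S,2S)-3-methyl-2-[(triethylsilyloxy)methyl]cyclohex-3-ene-1-carboxylate | CC1=CCC[C@H](C(=O)OC)[C@@H]1CO[Si](CC)(CC)CC
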